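A leftover of undissolved solid substrate at 3.0 min was what I looked for first, since the rate written for dissolution contains no charge.

    solid substrate ⇌ dissolved substrate, rate k1*(cs1 - [dissolved substrate]) while solid is left; crystals form when [dissolved substrate] > cs1 (cs1 = 0.49 M, k1 = 0.0173 s⁻¹)
    2 dissolved substrate → side product (k2 = 0.00254 L mol⁻¹ s⁻¹)
    dissolved substrate + reagent → target (k3 = 0.0305 L mol⁻¹ s⁻¹)
    gas ⇌ reagent, rate k4*(csat - [reagent]) (k4 = 0.423 s⁻¹, csat = 200 mM)
    2 reagent → self-condensation product (k5 = 0.0238 L mol⁻¹ s⁻¹)

solid substrate 0.80 M; gas 200 mM (held); time 3.0 min

- percentages count the solid substrate that a species holds: one side product counts as two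
- for a step with 2 of a species take k times the square, and two of it per event
- solid, in amounts per volume of the solution: solid substrate
- at the start none of reagent is dissolved
- at the start none of the solid substrate is in solution
- run time (flask): 3.0 min

1. the target standing at 3.0 min, as a percentage of the solid substrate charged
2. the change that raises the amount of target at 3.0 min, in percent of the solid substrate charged most ("none" if none brings more than 2 percentage points) (Wednesday's / Thursday's / Sunday's / Saturday's / none)
3. amount of target at 3.0 min, in percent of the solid substrate charged, after Thursday's

I ranked the clocks of this flask from fastest to slowest, against a run of 180 s: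

- reagent fed across from the gas, 2.36 s: after this, reagent stands near saturation;
- dissolution, 57.8 s: dissolved substrate climbs within the run;
- reagent self-condensing, 105 s: a steady drain on reagent;
- capture of dissolved substrate by reagent, 164 s: target accumulates across the run;
- side-product formation, 402 s: slower than the run, even at the solubility.

Since the feed clock is much shorter than the self-condensation clock, I held reagent at saturation, which makes capture pseudo-first-order with constant c, the target-forming rate constant times the saturation concentration. Since the side-product clock is longer than the run, I dropped that step, knowing both choices lean high. With a the dissolution coefficient and σ the solubility: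

κ = a + c = 0.0234 s⁻¹

S∞ = aσ/κ = 0.362 M

L = (1 − e^(−κt))/κ = 42.1 s

P = c·S∞·(t − L) = 0.305 M

I call P the charge-free target, the target in moles per litre reached by the end of a run during which solid stands. The solid this requires is 0.662 M, less than the 0.80 M charged, so I committed to 38.1 %. Doubling c for Thursday's gave 64.1 %; I did not reckon the other changes.

The forecast, which differed from my figures, gave 35.3 %, 59.6 % and Thursday's, holding that reagent “sits quasi-steady just below csat”.

The simulation gave 35.2 %, 59.5 % and Thursday's, whose gain of 24 percentage points compares with 15 points for Wednesday's. This flask therefore held 0.282 M of target, with 13.5 % of its charge still solid. For the neighbour charged with 1.4 M, P divided by the charge gave 21.8 %, and this flask's simulated molarity divided the same way gave 20.1 %. The neighbour gave 20.1 %, with 50.6 % of its own charge still solid, which is 0.281 M of target.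

Its constants are assumed.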